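## Retrosynthetic overview

1. The acetate goes on last. The furanone (O1, C2, C3, C4, C5) is closed by O1–C5 bromolactonisation of an enynoic acid whose carboxyl group is cis to a bromoalkyne; this closure also makes C6Br2.
2. The feature used: C3 carries both the ring carbonyl C2 and the carbinol C1'. The C1' oxygen can therefore hold C2 in a four-membered lactone (O, C2, C3, C1') that is not part of the target.
3. That β-lactone comes from a palladium-catalysed bromocarbonylation of an (R)-silyl diynol with CO. C4–Br, C2–C3 and C2–O(C1') form in one step, and anti addition places the alkynyl group cis to C2.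
4. The diynol comes from 1,4-bis(trimethylsilyl)buta-1,3-diyne and butanoyl chloride by acylation and asymmetric transfer hydrogenation, which sets C1'.
5. Ring order: the temporary β-lactone first, the furanone second, after the lactone has been opened.

Key step: step 3

Remark: atoms are labelled as in the furanone (O1, C2 carbonyl, C3, C4, C5, exocyclic C6), with the side-chain carbinol as C1'; the stereocentre C1' of the target is read as (R).

## Route

Step 1
Reactants: 1 1,4-bis(trimethylsilyl)buta-1,3-diyne; 2 butanoyl chloride
Product: 3 8-(trimethylsilyl)octa-5,7-diyn-4-one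
Conditions: AlCl3 (1.1 equiv), CH2Cl2, 0 °C
Reagents that add atoms: none
Why: Friedel–Crafts acylation with ipso-desilylation, in which the acylium ion attacks a silicon-bearing alkyne carbon and Me3SiCl is lost, and the new ketone deactivates the diyne so that the second silyl group should stay.

Step 2
Reactants: 3 8-(trimethylsilyl)octa-5,7-diyn-4-one
Product: 4 (4R)-8-(trimethylsilyl)octa-5,7-diyn-4-ol
Conditions: Ru[(R,R)-TsNCH(Ph)CH(Ph)NH](p-cymene) (2 mol%), i-PrOH, rt
Reagents that add atoms: none
Why: Noyori asymmetric transfer hydrogenation of an alkynyl ketone, in which the diynyl group takes the place of the aryl group in the CH/π-controlled transition state, so that the (R,R)-ligand should deliver hydride to the face that gives the (R)-carbinol, as with other alkyl alkynyl ketones.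

Step 3
Reactants: 4 (4R)-8-(trimethylsilyl)octa-5,7-diyn-4-ol; 5 carbon monoxide
Product: 6 (3E,4R)-3-[1-bromo-3-(trimethylsilyl)prop-2-yn-1-ylidene]-4-propyloxetan-2-one
Conditions: PdBr2 (10 mol%), CuBr2 (2.5 equiv), LiBr (6 equiv), CO (1 atm), propylene oxide (2 equiv), THF, 0 °C to rt
Reagents that add atoms: copper dibromide (bromine on C4, drawn from the bromide pool it shares with LiBr), [Cu+2].[Br-].[Br-]
Why: Proposed new method: divalent palladium π-bound to the carbinol-proximal C3≡C4 bond is attacked at C4 by free bromide from the face opposite the metal (anti-bromopalladation), the C3–Pd vinyl species inserts CO, and the C1' oxygen closes a five-membered acyl–alkoxy palladacycle that gives the β-lactone by C–O reductive elimination, after which CuBr2 reoxidises zerovalent palladium. The closest known reaction type is the PdCl2–CuCl2 halopalladation–cyclocarbonylation of 2-alkynols to α-(haloalkylidene)-β-lactones, which puts halide and carbonyl on the same carbons but adds them syn; anti-halopalladation of alkynes at high halide concentration is known separately, and neither that mode in a cyclocarbonylation nor a conjugated diynol has been shown. The four-membered ring (O, C2, C3, C1') closes by acyl C2–O bond formation at palladium, formally a 4-exo-trig lactonisation. No stereocentre is formed: the C1'–O bond is never broken, so C1' stays (R), and the E geometry of C3=C4 (alkynyl cis to C2, bromine cis to C1') is the direct result of anti addition. The step needs reaction at the proximal alkyne with bromide on C4 and palladium on C3; the substrate should secure this because bromide goes to the carbon remote from the inductively withdrawing C1' oxygen, as in the known syn series, because the branched carbinol carbon shields C3 from external bromide, and because the trimethylsilyl group shields C5≡C6. The anti mode is not secured by the substrate but by the medium (LiBr in excess so that external attack outruns Pd–Br insertion, propylene oxide to take up HBr so that the vinylpalladium is carbonylated and not protonated), and this is the open point of the step.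

Step 4
Reactants: 6 (3E,4R)-3-[1-bromo-3-(trimethylsilyl)prop-2-yn-1-ylidene]-4-propyloxetan-2-one
Product: 7 (3E,4R)-3-(1,3-dibromoprop-2-yn-1-ylidene)-4-propyloxetan-2-one
Conditions: NBS (1.1 equiv), AgNO3 (10 mol%), acetone, rt, dark
Reagents that add atoms: N-bromosuccinimide, O=C1CCC(=O)N1Br
Why: Silver-assisted desilylative bromination of an alkynylsilane (a silver acetylide is brominated by NBS), a neutral exchange that should leave the lactone, the vinyl bromide and C1' untouched and is placed before any free carboxylic acid exists that silver could cyclise onto the alkyne.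

Step 5
Reactants: 7 (3E,4R)-3-(1,3-dibromoprop-2-yn-1-ylidene)-4-propyloxetan-2-one
Product: 8 (2E)-3,5-dibromo-2-[(1R)-1-hydroxybutyl]pent-2-en-4-ynoic acid
Conditions: LiOH·H2O (1.2 equiv), THF/H2O 3:1, 0 °C, short reaction time; then cold 1 M HCl to pH 3; used crude
Reagents that add atoms: lithium hydroxide, [Li+].[OH-]
Why: Saponification of a β-lactone by acyl–oxygen cleavage, which should be much faster at the strained carbonyl than attack at C4 or at the bromoalkyne; the C1'–O bond is not broken, so C1' stays (R) and the carboxyl group stays cis to the alkynyl group.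

Step 6
Reactants: 8 (2E)-3,5-dibromo-2-[(1R)-1-hydroxybutyl]pent-2-en-4-ynoic acid
Product: 9 4-bromo-5-(dibromomethylidene)-3-[(1R)-1-hydroxybutyl]furan-2(5H)-one
Conditions: NBS (1.1 equiv), KHCO3 (0.2 equiv), MeCN, 0 °C, dark
Reagents that add atoms: N-bromosuccinimide, O=C1CCC(=O)N1Br
Why: Bromolactonisation of an enynoic acid, in which the bromonium-activated bromoalkyne is attacked by the carboxylate at C5 (the alkyne carbon without bromine) in a 5-exo-dig closure that forms O1–C5 and leaves C6 with two bromines, so that no alkene geometry has to be controlled.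

Step 7
Reactants: 9 4-bromo-5-(dibromomethylidene)-3-[(1R)-1-hydroxybutyl]furan-2(5H)-one
Product: 10 (1R)-1-[4-bromo-5-(dibromomethylidene)-2-oxo-2,5-dihydrofuran-3-yl]butyl acetate
Conditions: Ac2O (1.5 equiv), Sc(OTf)3 (1 mol%), MeCN, −20 to 0 °C
Reagents that add atoms: acetic anhydride, CC(=O)OC(C)=O
Why: Lewis acid-catalysed acetylation of a secondary alcohol, which touches only the O–H bond (retention at C1') and is chosen over amine-base conditions because the 4-bromo-5-ylidene furanone tolerates acid but adds nucleophiles.

## Compound list

1 | 1,4-bis(trimethylsilyl)buta-1,3-diyne | C[Si](C)(C)C#CC#C[Si](C)(C)C | starting material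
2 | butanoyl chloride | CCCC(Cl)=O | starting material
3 | 8-(trimethylsilyl)octa-5,7-diyn-4-one | CCCC(=O)C#CC#C[Si](C)(C)C | intermediate
4 | (4R)-8-(trimethylsilyl)octa-5,7-diyn-4-ol | CCC[C@@H](O)C#CC#C[Si](C)(C)C | intermediate
5 | carbon monoxide | [C-]#[O+] | starting material
6 | (3E,4R)-3-[1-bromo-3-(trimethylsilyl)prop-2-yn-1-ylidene]-4-propyloxetan-2-one | CCC[C@H]1OC(=O)/C1=C(/Br)C#C[Si](C)(C)C | intermediate
7 | (3E,4R)-3-(1,3-dibromoprop-2-yn-1-ylidene)-4-propyloxetan-2-one | CCC[C@H]1OC(=O)/C1=C(/Br)C#CBr | intermediate
8 | (2E)-3,5-dibromo-2-[(1R)-1-hydroxybutyl]pent-2-en-4-ynoic acid | CCC[C@@H](O)/C(C(=O)O)=C(\Br)C#CBr | intermediate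
9 | 4-bromo-5-(dibromomethylidene)-3-[(1R)-1-hydroxybutyl]furan-2(5H)-one | CCC[C@@H](O)C1=C(Br)C(=C(Br)Br)OC1=O | intermediate
10 | (1R)-1-[4-bromo-5-(dibromomethylidene)-2-oxo-2,5-dihydrofuran-3-yl]butyl acetate | CCC[C@@H](OC(C)=O)C1=C(Br)C(=C(Br)Br)OC1=O | target

## Step count and risks

Total steps: 7. Longest linear sequence: 7 steps (1 and 2 to 10).

**Step 3 (goes beyond known chemistry).** What may go wrong: syn delivery of bromide and palladium, which gives the geometric isomer with C2 trans to the alkynyl group; bromide attack at C3 followed by closure to a five-membered butenolide; or opening of the strained lactone by bromide. The fallback uses known chemistry, sets out from 4 and comes back at 6. Hydroxyl-directed anti-carbomagnesiation of 4 with CH2=CHMgCl (excess, THF/toluene, heat) is known for 2-alkynols to put the carbon group on the carbinol-proximal carbon and magnesium on the distal carbon within a five-membered alkoxide chelate. Quenching the vinylmagnesium with NBS should give (4R,5Z)-6-bromo-5-ethenyl-8-(trimethylsilyl)oct-5-en-7-yn-4-ol F1, in which bromine is already cis to C1'. Lemieux–Johnson cleavage of the monosubstituted vinyl group (OsO4 cat., NaIO4, 2,6-lutidine, dioxane/H2O) should give (2E)-3-bromo-2-[(1R)-1-hydroxybutyl]-5-(trimethylsilyl)pent-2-en-4-ynal F2. Pinnick oxidation (NaClO2, NaH2PO4, 2-methylbut-2-ene, t-BuOH/H2O) should give (2E)-3-bromo-2-[(1R)-1-hydroxybutyl]-5-(trimethylsilyl)pent-2-en-4-ynoic acid F3. β-Lactonisation by carboxyl activation (PhSO2Cl, pyridine, 0 °C; the C1'–O bond is kept) returns to 6.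

**Step 6.** What may go wrong: 6-endo closure onto C6 to a 2-pyranone, or non-selective bromination. The fallback sets out from 8 and comes back at 9. Ag2CO3-catalysed cycloisomerisation of 8 (acetone, rt) is exo-selective for enynoic acids of this geometry and proceeds by anti oxymetalation and protodemetalation; it should give (5Z)-4-bromo-5-(bromomethylidene)-3-[(1R)-1-hydroxybutyl]furan-2(5H)-one F4. Addition of Br2 to the exocyclic enol-lactone double bond (CH2Cl2, −78 °C) should give 4,5-dibromo-5-(dibromomethyl)-3-[(1R)-1-hydroxybutyl]furan-2(5H)-one F5 as a mixture at C5. Et3N then removes HBr across C5–C6 to give 9.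

**Step 2.** What may go wrong: incomplete enantioface discrimination, or degradation of the electrophilic silyl diynone under the basic amido catalyst (conjugate addition of isopropoxide, loss of the silyl group). The fallback sets out from 1 and comes back at 4. Monodesilylation of 1 with MeLi·LiBr (THF, rt) gives lithium 4-(trimethylsilyl)buta-1,3-diyn-1-ide F6, and protonation gives buta-1,3-diyn-1-yl(trimethyl)silane F7. Catalytic enantioselective alkynylation of butanal with F7 (Et2Zn, chiral ProPhenol ligand, Ph3P=O, toluene, 0 °C; the ligand enantiomer chosen to give the (R)-carbinol) forms the C1'–C3 bond and the stereocentre in one step and should give 4 directly.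

## Further compounds

F1 | step 3 | (4R,5Z)-6-bromo-5-ethenyl-8-(trimethylsilyl)oct-5-en-7-yn-4-ol | CCC[C@@H](O)/C(C=C)=C(\Br)C#C[Si](C)(C)C
F2 | step 3 | (2E)-3-bromo-2-[(1R)-1-hydroxybutyl]-5-(trimethylsilyl)pent-2-en-4-ynal | CCC[C@@H](O)/C(C=O)=C(\Br)C#C[Si](C)(C)C
F3 | step 3 | (2E)-3-bromo-2-[(1R)-1-hydroxybutyl]-5-(trimethylsilyl)pent-2-en-4-ynoic acid | CCC[C@@H](O)/C(C(=O)O)=C(\Br)C#C[Si](C)(C)C
F4 | step 6 | (5Z)-4-bromo-5-(bromomethylidene)-3-[(1R)-1-hydroxybutyl]furan-2(5H)-one | CCC[C@@H](O)C1=C(Br)/C(=C/Br)OC1=O
F5 | step 6 | 4,5-dibromo-5-(dibromomethyl)-3-[(1R)-1-hydroxybutyl]furan-2(5H)-one | CCC[C@@H](O)C1=C(Br)C(Br)(C(Br)Br)OC1=O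
F6 | step 2 | lithium 4-(trimethylsilyl)buta-1,3-diyn-1-ide | [Li]C#CC#C[Si](C)(C)C
F7 | step 2 | buta-1,3-diyn-1-yl(trimethyl)silane | C#CC#C[Si](C)(C)C
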